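**Plan** (upper tetralone: C1 ketone, C3 aryl, C4 OH, C5 OH, C7 CH3; lower tetralone primed: C1' ketone, C4' OH, C6' CH3, C7' link, C8' OH)
1. Retrosynthesis: the two phenolic benzyl ethers come off last. The C1 ketone is traced back to a C1=C2 styrene bond. Then the C3–C7' bond is cut while the C4 oxygen is tied back to C1.
2. Enabling feature: in the non-aromatic ring C1–C2–C3–C4–C4a–C8a, the C4–OH and the C3–aryl group are vicinal and cis, and C1 (1,4 to C4) is also oxygenated. C1 and C4 are therefore the bridgeheads of a 1,4-epoxy-1,4-dihydronaphthalene, whose strained C2=C3 bond takes up an aryl–metal from the oxygen face and then expels the bridge oxygen from C1.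
3. Lower half, forward: a double Friedel–Crafts acylation of 4-chloro-3-methylphenol with maleic anhydride closes the second ring. Reductive dechlorination/ketonisation, asymmetric transfer hydrogenation, ortho-bromination, O-benzylation and borylation follow.
4. Upper half, forward: O-benzylation of 3-bromo-5-methylphenol and an aryne/furan [4+2] cycloaddition build the oxabicycle (the temporary ring) in two steps.
5. Union and finish: rhodium-catalysed asymmetric arylative ring opening, iron-catalysed Wacker-type oxidation of C1=C2, hydrogenolysis.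
6. Stereochemistry: C4' (R) comes from the catalyst-controlled transfer hydrogenation. C3 (R) and C4 (S) both come from the ring opening, cis through exo syn-addition and absolute sense through the chiral ligand.

Key step: step 9

Assumption: the enantiomer of the Josiphos ligand is taken to be the one that delivers the (1S,2R)-dihydronaphthalenol.

**Step 1**
Reactants: 1 4-chloro-3-methylphenol; 2 maleic anhydride
Product: 3 8-chloro-5-hydroxy-7-methylnaphthalene-1,4-dione
Conditions: AlCl3/NaCl melt, 180 °C; then aq HCl
Reagents that add atoms: none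
Why: Double Friedel–Crafts acylation closes the quinone ring on the only pair of adjacent free positions of 1 (C5/C6), so the regiochemistry is unambiguous and the chlorine ends up para to the OH.

**Step 2**
Reactants: 3 8-chloro-5-hydroxy-7-methylnaphthalene-1,4-dione
Product: 6 5-hydroxy-7-methyl-2,3-dihydronaphthalene-1,4-dione, via chlorohydroquinone 4 (not isolated), via 7-methylnaphthalene-1,4,5-triol 5 (not isolated)
Conditions: SnCl2·2H2O, 4 M HCl, THF, 60 °C; extraction under Ar; then CF3CO2H, rt
Reagents that add atoms: none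
Why: Tin(II) reduces the quinone to the hydroquinone, whose electron-rich ring is protonated at C8 and loses chloride reductively (reductive dehalogenation), and acid then shifts the hydronaphthoquinone to its 2,3-dihydro-1,4-dione tautomer, which the peri O–H···O=C hydrogen bond favours (keto–enol tautomerisation).

**Step 3**
Reactants: 6 5-hydroxy-7-methyl-2,3-dihydronaphthalene-1,4-dione
Product: 7 (4R)-4,8-dihydroxy-6-methyl-3,4-dihydronaphthalen-1(2H)-one, (R)-shinanolone
Conditions: RuCl[(R,R)-TsDPEN](p-cymene) (1 mol %), HCO2H/Et3N 5:2, CH2Cl2, rt, Ar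
Reagents that add atoms: none
Why: Noyori asymmetric transfer hydrogenation should reduce only the non-chelated aryl ketone, because the other carbonyl is deactivated by the peri OH, and the (R,R)-catalyst should give the R carbinol as it does with 1-tetralone.

**Step 4**
Reactants: 7 (R)-shinanolone
Product: 8 (4R)-7-bromo-4,8-dihydroxy-6-methyl-3,4-dihydronaphthalen-1(2H)-one
Conditions: NBS (1.0 equiv), i-Pr2NH (10 mol %), CH2Cl2, 0 °C
Reagents that add atoms: N-bromosuccinimide, O=C1CCC(=O)N1Br
Why: Amine-catalysed ortho-selective electrophilic bromination of a phenol delivers bromine from an N-bromoamine bound to the OH, C7 is the only free ortho position, and the para position C5 is crowded by the 6-CH3 and the peri C4 carbinol.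

**Step 5**
Reactants: 8 (4R)-7-bromo-4,8-dihydroxy-6-methyl-3,4-dihydronaphthalen-1(2H)-one
Product: 9 (4R)-8-(benzyloxy)-7-bromo-4-hydroxy-6-methyl-3,4-dihydronaphthalen-1(2H)-one
Conditions: BnBr, K2CO3, DMF, 50 °C
Reagents that add atoms: benzyl bromide, BrCc1ccccc1
Why: Williamson ether synthesis under carbonate conditions alkylates only the phenoxide and leaves the secondary alcohol and its stereocentre untouched.

**Step 6**
Reactants: 9 (4R)-8-(benzyloxy)-7-bromo-4-hydroxy-6-methyl-3,4-dihydronaphthalen-1(2H)-one
Product: 10 (4R)-8-(benzyloxy)-4-hydroxy-6-methyl-7-(4,4,5,5-tetramethyl-1,3,2-dioxaborolan-2-yl)-3,4-dihydronaphthalen-1(2H)-one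
Conditions: B2pin2, XPhos Pd G2 (3 mol %), KOAc, 1,4-dioxane, 90 °C
Reagents that add atoms: bis(pinacolato)diboron, CC1(C)OB(OC1(C)C)B1OC(C)(C)C(C)(C)O1
Why: Miyaura borylation with a bulky biarylphosphine handles doubly ortho-substituted aryl bromides, and the weak acetate base tolerates the ketone, the alcohol and the benzyl ether.

**Step 7**
Reactants: 11 3-bromo-5-methylphenol
Product: 12 1-(benzyloxy)-3-bromo-5-methylbenzene
Conditions: BnBr, K2CO3, acetone, reflux
Reagents that add atoms: benzyl bromide, BrCc1ccccc1
Why: Williamson ether synthesis installs the same neutral-cleavable phenol protection as in the lower half.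

**Step 8**
Reactants: 12 1-(benzyloxy)-3-bromo-5-methylbenzene; 13 furan
Product: 16 rac-5-(benzyloxy)-7-methyl-1,4-dihydro-1,4-epoxynaphthalene, via aryllithium 14 (not isolated), via aryne 15 (not isolated)
Conditions: LDA, furan (excess), THF, −78 °C to rt
Reagents that add atoms: none
Why: Directed ortho-lithiation at the most acidic C–H (between OBn and Br), loss of LiBr, and aryne/furan Diels–Alder cycloaddition close the upper carbocycle and the oxygen bridge together, placing OBn peri to bridgehead C4.

**Step 9**
Reactants: 10 (4R)-arylboronate; 16 rac-5-(benzyloxy)-7-methyl-1,4-dihydro-1,4-epoxynaphthalene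
Product: 17 (4R)-8-(benzyloxy)-7-[(1S,2R)-8-(benzyloxy)-1-hydroxy-6-methyl-1,2-dihydronaphthalen-2-yl]-4-hydroxy-6-methyl-3,4-dihydronaphthalen-1(2H)-one
Conditions: [Rh(cod)Cl]2 (2.5 mol %), PPF-P(t-Bu)2 (Josiphos, 5.5 mol %) as the single enantiomer that leads to 17, aq Cs2CO3, THF, rt to 40 °C; chromatography on Et3N-deactivated silica
Reagents that add atoms: none
Why: Boron-to-rhodium transfer from 10 to the Rh(I) hydroxide–Josiphos complex gives an aryl–rhodium species that adds syn across the strained C2=C3 bond of 16 from the exo face (the face of the oxygen bridge), and the C2–Rh alkyl so formed expels the bridge oxygen from C1 by β-oxygen elimination, which creates C1=C2 and the C4 alkoxide before water regenerates Rh–OH. The closest known reaction type is the rhodium-catalysed asymmetric ring opening of 7-oxabenzonorbornadienes with arylboron reagents to cis-2-aryl-1,2-dihydronaphthalen-1-ols, together with the ligand-controlled regiodivergent opening of racemic oxabicycles that are unsymmetrical only in the arene. The step closes no ring: it opens the temporary 1,4-epoxy bridge, whose oxygen stays behind as the C4 hydroxyl. C4 keeps the configuration it has in the (1R,4S)-enantiomer of 16, C3 is set cis to it because the bowl shape of the bicycle leaves only the exo face open, and the absolute sense follows from the ligand, which decides which of the two alkene carbons takes the aryl group. The selectivity needed is that between C3 and C2: the distant OBn and CH3 groups give the alkene almost no bias, so under ligand control the (1R,4S)-enantiomer should be arylated at C3 to give 17 and the (1S,4R)-enantiomer at the carbon next to its other bridgehead to give a constitutional isomer that chromatography removes, which limits 17 to half of the material. The position on the lower ring (C7') is fixed by the boron atom, and the aryl ketone and free C4' hydroxyl of 10 should be spectators toward aryl–Rh(I) at this temperature.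

**Step 10**
Reactants: 17 cis-2-aryl-1,2-dihydronaphthalen-1-ol
Product: 18 (4R)-8-(benzyloxy)-7-[(1S,2R)-8-(benzyloxy)-1-hydroxy-6-methyl-4-oxo-1,2,3,4-tetrahydronaphthalen-2-yl]-4-hydroxy-6-methyl-3,4-dihydronaphthalen-1(2H)-one
Conditions: Fe(dbm)3 (5 mol %), PhSiH3 (2 equiv), EtOH/THF, air, rt
Reagents that add atoms: dioxygen, O=O
Why: In this iron-catalysed Wacker-type oxidation (a Mukaiyama-type hydrogen-atom-transfer process) an iron hydride puts H on C2, the benzylic C1 radical is trapped by O2 and the iron peroxide collapses to the aryl ketone, all under neutral conditions at room temperature that should spare the dehydration-prone C4 carbinol and create no stereocentre.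

**Step 11**
Reactants: 18 bis(benzyl ether)
Product: 19 (4R)-7-[(1S,2R)-1,8-dihydroxy-6-methyl-4-oxo-1,2,3,4-tetrahydronaphthalen-2-yl]-4,8-dihydroxy-6-methyl-3,4-dihydronaphthalen-1(2H)-one (target)
Conditions: H2 (1 atm), 10 % Pd/C, EtOAc, rt
Reagents that add atoms: none
Why: Neutral catalytic hydrogenolysis cleaves aryl benzyl ethers faster than it attacks the two secondary benzylic alcohols or the aryl ketones on acyl-deactivated rings, and it touches no stereocentre.

**Compound list**
1 | 4-chloro-3-methylphenol | Cc1cc(O)ccc1Cl | starting material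
2 | maleic anhydride | O=C1C=CC(=O)O1 | starting material
3 | 8-chloro-5-hydroxy-7-methylnaphthalene-1,4-dione | Cc1cc(O)c2C(=O)C=CC(=O)c2c1Cl | intermediate
4 | 8-chloro-7-methylnaphthalene-1,4,5-triol | Cc1cc(O)c2c(O)ccc(O)c2c1Cl | intermediate (not isolated)
5 | 7-methylnaphthalene-1,4,5-triol | Cc1cc(O)c2c(O)ccc(O)c2c1 | intermediate (not isolated)
6 | 5-hydroxy-7-methyl-2,3-dihydronaphthalene-1,4-dione | Cc1cc(O)c2C(=O)CCC(=O)c2c1 | intermediate
7 | (4R)-4,8-dihydroxy-6-methyl-3,4-dihydronaphthalen-1(2H)-one | Cc1cc2c(c(O)c1)C(=O)CC[C@H]2O | intermediate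
8 | (4R)-7-bromo-4,8-dihydroxy-6-methyl-3,4-dihydronaphthalen-1(2H)-one | Cc1cc2c(c(O)c1Br)C(=O)CC[C@H]2O | intermediate
9 | (4R)-8-(benzyloxy)-7-bromo-4-hydroxy-6-methyl-3,4-dihydronaphthalen-1(2H)-one | Cc1cc2c(c(OCc3ccccc3)c1Br)C(=O)CC[C@H]2O | intermediate
10 | (4R)-8-(benzyloxy)-4-hydroxy-6-methyl-7-(4,4,5,5-tetramethyl-1,3,2-dioxaborolan-2-yl)-3,4-dihydronaphthalen-1(2H)-one | Cc1cc2c(c(OCc3ccccc3)c1B4OC(C)(C)C(C)(C)O4)C(=O)CC[C@H]2O | intermediate
11 | 3-bromo-5-methylphenol | Cc1cc(O)cc(Br)c1 | starting material
12 | 1-(benzyloxy)-3-bromo-5-methylbenzene | Cc1cc(Br)cc(OCc2ccccc2)c1 | intermediate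
13 | furan | c1ccoc1 | starting material
14 | [2-(benzyloxy)-6-bromo-4-methylphenyl]lithium | [Li]c1c(Br)cc(C)cc1OCc2ccccc2 | intermediate (not isolated)
15 | 3-(benzyloxy)-5-methylbenzyne | CC1=CC#CC(OCc2ccccc2)=C1 | intermediate (not isolated)
16 | rac-5-(benzyloxy)-7-methyl-1,4-dihydro-1,4-epoxynaphthalene (racemate; the productive (1R,4S)-enantiomer is written) | Cc1cc(OCc2ccccc2)c3c(c1)[C@H]4C=C[C@@H]3O4 | intermediate
17 | (4R)-8-(benzyloxy)-7-[(1S,2R)-8-(benzyloxy)-1-hydroxy-6-methyl-1,2-dihydronaphthalen-2-yl]-4-hydroxy-6-methyl-3,4-dihydronaphthalen-1(2H)-one | Cc1cc(OCc2ccccc2)c3c(c1)C=C[C@H](c4c(C)cc5c(c4OCc6ccccc6)C(=O)CC[C@H]5O)[C@@H]3O | intermediate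
18 | (4R)-8-(benzyloxy)-7-[(1S,2R)-8-(benzyloxy)-1-hydroxy-6-methyl-4-oxo-1,2,3,4-tetrahydronaphthalen-2-yl]-4-hydroxy-6-methyl-3,4-dihydronaphthalen-1(2H)-one | Cc1cc(OCc2ccccc2)c3c(c1)C(=O)C[C@H](c4c(C)cc5c(c4OCc6ccccc6)C(=O)CC[C@H]5O)[C@@H]3O | intermediate
19 | (4R)-7-[(1S,2R)-1,8-dihydroxy-6-methyl-4-oxo-1,2,3,4-tetrahydronaphthalen-2-yl]-4,8-dihydroxy-6-methyl-3,4-dihydronaphthalen-1(2H)-one | Cc1cc(O)c2c(c1)C(=O)C[C@H](c1c(C)cc3c(c1O)C(=O)CC[C@H]3O)[C@@H]2O | target

**Total step count:** 11. **Longest linear sequence:** 9 (steps 1–6, then 9–11).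

**Steps most likely to fail**

**1. Step 9.**
- What may go wrong: boron-to-rhodium transfer of the doubly ortho-substituted aryl group may be slow. Protodeboronation may then compete, and ligand control over the site of arylation may erode.
- Fallback: it sets out from bromide 9 and oxabicycle 16 and comes back at 17, so step 6 is skipped. The aryl–metal is made by oxidative addition instead of transmetalation, in a palladium-catalysed reductive arylative ring opening of the oxabicycle (Pd(II) chloride with a chiral bisphosphine such as (R)-BINAP, Zn powder, Et3N, THF, 60 °C).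
- Syn exo carbopalladation and β-oxygen elimination give the same cis-2-aryl-1,2-dihydronaphthalen-1-ol, and zinc returns Pd(0). No new compound is made (F0).

**2. Step 10.**
- What may go wrong: the 1,2-dihydronaphthalen-1-ol may aromatise by dehydration. Hydrogen may be abstracted at the doubly activated C3–H. The oxidation may also stop at the alcohol level.
- Fallback: it sets out from 17 and comes back at 18, and it separates protection, hydration and oxidation.
  - TESOTf/2,6-lutidine (CH2Cl2, −78 °C) gives the bis(triethylsilyl) ether F1.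
  - Mukaiyama hydration (Mn(dpm)3, PhSiH3, O2, i-PrOH, 0 °C) gives the C1 benzylic alcohol F2 as an epimer mixture of no consequence.
  - Dess–Martin oxidation of the only free hydroxyl gives the silylated diketone F3.
  - HF·pyridine (THF, 0 °C) releases 18.

**3. Step 4.**
- What may go wrong: ortho/para selectivity may be poor, with attack at C5 or double bromination.
- Fallback: it sets out from 7 and comes back at 8, and it blocks C5 with a bulky peri group.
  - TIPSCl/imidazole (DMF) silylates the free alcohol rather than the chelated phenol and gives the 4-O-triisopropylsilyl ether F4.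
  - The same bromination, now with C5 walled in by the 6-CH3 and the peri silyloxy group, gives the 7-bromo silyl ether F5.
  - TBAF/AcOH (THF) returns 8.

**Further compounds**
F0 | step 9 | none | none
F1 | step 10 | bis(triethylsilyl) ether of 17 | Cc1cc(OCc2ccccc2)c3c(c1)C=C[C@H](c4c(C)cc5c(c4OCc6ccccc6)C(=O)CC[C@H]5O[Si](CC)(CC)CC)[C@@H]3O[Si](CC)(CC)CC
F2 | step 10 | C1 benzylic alcohol from hydration of F1 (C1 epimers) | Cc1cc(OCc2ccccc2)c3c(c1)C(O)C[C@H](c4c(C)cc5c(c4OCc6ccccc6)C(=O)CC[C@H]5O[Si](CC)(CC)CC)[C@@H]3O[Si](CC)(CC)CC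
F3 | step 10 | bis(triethylsilyl) ether of 18 | Cc1cc(OCc2ccccc2)c3c(c1)C(=O)C[C@H](c4c(C)cc5c(c4OCc6ccccc6)C(=O)CC[C@H]5O[Si](CC)(CC)CC)[C@@H]3O[Si](CC)(CC)CC
F4 | step 4 | (4R)-8-hydroxy-6-methyl-4-[(triisopropylsilyl)oxy]-3,4-dihydronaphthalen-1(2H)-one | Cc1cc2c(c(O)c1)C(=O)CC[C@H]2O[Si](C(C)C)(C(C)C)C(C)C
F5 | step 4 | (4R)-7-bromo-8-hydroxy-6-methyl-4-[(triisopropylsilyl)oxy]-3,4-dihydronaphthalen-1(2H)-one | Cc1cc2c(c(O)c1Br)C(=O)CC[C@H]2O[Si](C(C)C)(C(C)C)C(C)C
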